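**Strategy.** In germacrane numbering, C3 and C8 lie 1,6 across the ten-membered ring, so the macrocycle is the perimeter of a bicycle: ring A (C3, C4, C5, C6, C7, C8) and ring B (C8, C9, C10, C1, C2, C3) share a C3=C8 double bond. Cutting that tetrasubstituted ring-fusion alkene with ozone creates the C3 and C8 ketones and releases the ten-membered ring in one operation, with no new carbon–carbon bond. The precursor is an octalin carrying the cis-fused α-methylene lactone at C6/C7, the C4 methyl and the C10 methyl carbinol; it comes from an enantiopure methoxytetralin lactone by Birch reduction.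

Key step: step 11

Remarks on the chemistry (before the steps):
- Locants: from compound 15 on, germacrane locants are used (C1–C10 carbocycle, C11–C13 lactone carbons); β is the face that carries the C4 methyl.
- Assumption: the target is drawn as the open 10-hydroxy-3-ketone; its five-membered 3,10-hemiketal is a ring–chain tautomer of the same compound (this also holds for 26 and 27).
- Assumption: the enantiomer of the hydrogenation catalyst in step 6 is the one that delivers (1R,2S,4R)-14; its sense of induction on this substrate is checked in a first run.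
- C10 is the one stereocentre that is not set with control (step 8); the unwanted 10R epimer is removed there by chromatography and is not carried on.

Step 1
Reactants: 1 4-methoxyphenylboronic acid; 2 ethyl (E)-but-2-enoate
Product: 3 ethyl (3R)-3-(4-methoxyphenyl)butanoate
Conditions: [Rh(nbd)2]BF4 (1 mol%), (S)-BINAP, Et3N, 1,4-dioxane/H2O, 30 °C
Reagents that add atoms: none
Why: Rhodium-catalysed asymmetric 1,4-addition of an arylboronic acid to an enoate (Hayashi–Miyaura reaction): the aryl–rhodium species bearing (S)-BINAP inserts the (E)-enoate on one enantioface and water protonates the resulting oxa-π-allyl complex, which should set the benzylic stereocentre (the later C4) as R.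

Step 2
Reactants: 3 ethyl (3R)-3-(4-methoxyphenyl)butanoate
Product: 4 (3R)-3-(4-methoxyphenyl)butanoic acid
Conditions: LiOH, THF/H2O, rt; then HCl (aq)
Reagents that add atoms: lithium hydroxide, [Li+].[OH-]
Why: Plain ester saponification, which leaves the non-acidic benzylic stereocentre untouched.

Step 3
Reactants: 4 (3R)-3-(4-methoxyphenyl)butanoic acid; 5 (trimethylsilyl)diazomethane
Product: 7 (4R)-1-diazo-4-(4-methoxyphenyl)pentan-2-one, via acid chloride 6 (not isolated)
Conditions: (COCl)2, DMF (cat.), CH2Cl2, 0 °C to rt, evaporate; then 5, MeCN/THF, 0 °C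
Reagents that add atoms: none
Why: Acid chloride formation followed by C-acylation of (trimethylsilyl)diazomethane, chloride removing the silyl group (Arndt–Eistert-type diazoketone synthesis), a sequence that does not involve the stereocentre.

Step 4
Reactants: 7 (4R)-1-diazo-4-(4-methoxyphenyl)pentan-2-one
Product: 9 (4R)-7-methoxy-4-methyl-3,4-dihydronaphthalen-2(1H)-one, via azulenone 8 (not isolated)
Conditions: Rh2(OAc)4 (1 mol%), CH2Cl2, 40 °C, slow addition; then CF3CO2H (cat.), 0 °C
Reagents that add atoms: none
Why: Intramolecular Buchner reaction followed by acid-induced rearrangement: the rhodium carbenoid cyclopropanates the ipso/ortho bond of the anisole ring, the norcaradiene opens to azulenone 8, and CF3CO2H re-aromatizes it with shift of the carbenoid carbon to the ortho position, which should give the 2-tetralone with methoxy at C7, while the non-enolizable C4 stereocentre is carried through unchanged.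

Step 5
Reactants: 9 (4R)-7-methoxy-4-methyl-3,4-dihydronaphthalen-2(1H)-one; 10 ethyl bromoacetate
Product: 13 ethyl 2-[(4R)-7-methoxy-4-methyl-2-oxo-1,2,3,4-tetrahydronaphthalen-1-yl]acetate (both C1 epimers), via enamine 11 (not isolated), via iminium bromide 12 (not isolated)
Conditions: pyrrolidine, p-TsOH (cat.), toluene, reflux (–H2O); then 10, MeCN, 80 °C; then NaOAc, AcOH, H2O, rt
Reagents that add atoms: water, O
Why: Stork enamine alkylation: pyrrolidine forms only the aryl-conjugated C1=C2 enamine, which is mono-alkylated at C1 by the bromoacetate and then hydrolysed, and because C1 stays epimerizable (benzylic and α to the ketone) its configuration is left open here and settled in step 6.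

Step 6
Reactants: 13 ethyl 2-[(4R)-7-methoxy-4-methyl-2-oxo-1,2,3,4-tetrahydronaphthalen-1-yl]acetate
Product: 15 (3aS,5R,9bR)-8-methoxy-5-methyl-3a,4,5,9b-tetrahydronaphtho[2,1-b]furan-2(1H)-one, via hydroxy ester 14 (not isolated)
Conditions: H2 (10 atm), RuCl2(xylbinap)(daipen) (0.5 mol%, matched ligand pair of the appropriate hand), KOt-Bu (cat.), i-PrOH, 25 °C; then p-TsOH (cat.), toluene, 50 °C
Reagents that add atoms: none
Why: Noyori-type bifunctional ketone hydrogenation with dynamic kinetic resolution: C1 of 13 epimerizes quickly through its benzylic enolate under the basic conditions, the chiral ruthenium hydride reduces one C1 epimer only and transfers hydrogen to the carbonyl face anti to the C1 side chain, which should give the cis-1,2 hydroxy ester whose hydroxyl is also cis to the C4 methyl (hydride anti to both substituents, the sterically matched case), and acid then closes the cis-fused γ-lactone.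

Step 7
Reactants: 15 (3aS,5R,9bR)-8-methoxy-5-methyl-3a,4,5,9b-tetrahydronaphtho[2,1-b]furan-2(1H)-one
Product: 18 (3aS,5R,9bR)-5-methyl-3a,4,5,6,7,9b-hexahydronaphtho[2,1-b]furan-2,8(1H,9H)-dione, via lithium hydroxy carboxylate 16 (not isolated), via dihydroanisole enol ether 17 (not isolated)
Conditions: LiOH, THF/H2O, rt, evaporate; Li, NH3 (l), THF, t-BuOH, –78 to –33 °C; then (CO2H)2, THF/H2O, rt
Reagents that add atoms: water, O
Why: Birch reduction: after the lactone is opened to its lithium hydroxy carboxylate (a lactone or ester would be reduced by the metal, a carboxylate and an alkoxide are not), dissolving-metal reduction of the methoxy-substituted ring should stop at the 1,4-dihydro stage that keeps the tetrasubstituted C3=C8 alkene, and mild oxalic acid hydrolyses the enol ether to the non-conjugated β,γ-enone (C10 ketone) and re-closes the lactone.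

Step 8
Reactants: 18 (3aS,5R,9bR)-5-methyl-3a,4,5,6,7,9b-hexahydronaphtho[2,1-b]furan-2,8(1H,9H)-dione; 19 methylmagnesium bromide
Product: 20 (3aS,5R,8S,9bR)-8-hydroxy-5,8-dimethyl-3a,4,5,6,7,8,9,9b-octahydronaphtho[2,1-b]furan-2(1H)-one
Conditions: CeCl3 (dried), 19, THF, –78 °C; NH4Cl (aq); chromatographic removal of the 10R epimer
Reagents that add atoms: none
Why: CeCl3-promoted Grignard 1,2-addition (organocerium chemistry) is chemoselective for the ketone over the lactone at –78 °C and suppresses enolization of the β,γ-enone, but the carbonyl is remote from every stereocentre, so little facial bias is expected, the 10S alcohol 20 (hydroxyl α, methyl β) and its 10R epimer should both form and are separated by chromatography, and only 20 (assignment to be secured by NOE or X-ray) is taken on.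

Step 9
Reactants: 20 (3aS,5R,8S,9bR)-8-hydroxy-5,8-dimethyl-3a,4,5,6,7,8,9,9b-octahydronaphtho[2,1-b]furan-2(1H)-one; 21 N,N-dimethylmethyleneiminium iodide (Eschenmoser's salt)
Product: 22 C11-(dimethylaminomethyl) lactone (Mannich base of 20; C11 epimers)
Conditions: LiN(i-Pr)2 (2.3 equiv), THF, –78 °C; then 21, –78 to 0 °C; H2O
Reagents that add atoms: none
Why: Mannich reaction of a lactone enolate: LiN(i-Pr)2 removes the hydroxyl proton and the C11 α-proton and the enolate is aminomethylated by the preformed iminium salt, the configuration at C11 being irrelevant because that centre becomes trigonal in step 10.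

Step 10
Reactants: 22 C11-(dimethylaminomethyl) lactone
Product: 24 (3aS,5R,8S,9bS)-8-hydroxy-5,8-dimethyl-1-methylidene-3a,4,5,6,7,8,9,9b-octahydronaphtho[2,1-b]furan-2(1H)-one (octalin α-methylene lactone), via ammonium iodide 23 (not isolated)
Conditions: MeI, MeOH, rt, evaporate; then NaHCO3 (aq), CH2Cl2, rt
Reagents that add atoms: none
Why: Exhaustive N-methylation followed by base-induced β-elimination of trimethylamine (Hofmann-type E1cB elimination) should unveil the exocyclic C11=C13 double bond under conditions too mild to move it into the ring.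

Step 11
Reactants: 24 (3aS,5R,8S,9bS)-8-hydroxy-5,8-dimethyl-1-methylidene-3a,4,5,6,7,8,9,9b-octahydronaphtho[2,1-b]furan-2(1H)-one (octalin α-methylene lactone)
Product: 26 (4R,6S,7S,10S)-10-hydroxy-3,8-dioxogermacr-11(13)-en-12,6-olide, via ozonide 25 (not isolated)
Conditions: O3/O2 (1 equiv, metered to the Sudan Red 7B end point), CH2Cl2, –78 °C; then Me2S, –78 °C to rt
Reagents that add atoms: ozone, [O-][O+]=O
Why: Ozone adds as an electrophilic 1,3-dipole across the electron-rich tetrasubstituted C3=C8 bond, the primary ozonide fragments into a ketone and a carbonyl oxide held in the same ring, these recombine to ozonide 25 (or the C3 carbonyl oxide is caught by the C10 hydroxyl), and Me2S reduces the peroxide to the two ketones. The closest known reaction is the ozonolysis of 1,2,3,4,5,6,7,8-octahydronaphthalenes to cyclodecane-1,6-diones, that is alkene ozonolysis with reductive work-up. The ten-membered ring is not closed by bond formation: it is the perimeter of rings A and B and is set free when their shared bond is cut, so no mode of closure applies. No stereocentre is created, C3 and C8 become trigonal, and C4, C6, C7 and C10 are not touched under cold, neutral conditions. The step needs chemoselectivity for the ring-fusion alkene over the C11=C13 methylene: four alkyl groups make the former far more nucleophilic than the ester-conjugated methylene, and one equivalent of ozone metered against the indicator at –78 °C exploits that difference. The free C10 hydroxyl then holds the new C3 ketone as a five-membered hemiketal, which takes one partner out of a transannular aldol reaction.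

Step 12
Reactants: 26 (4R,6S,7S,10S)-10-hydroxy-3,8-dioxogermacr-11(13)-en-12,6-olide
Product: 27 (4R,6S,7R,8R,10S)-8,10-dihydroxy-3-oxogermacr-11(13)-en-12,6-olide
Conditions: Me4NBH(OAc)3, MeCN/AcOH, –30 to –20 °C; then NaHCO3 (aq)
Reagents that add atoms: none
Why: Evans–Saksena hydroxyl-directed reduction: the C10 hydroxyl (free in the open tautomer) exchanges with acetate on boron and the alkoxyborohydride delivers hydride to the C8 carbonyl through a six-membered chair transition state, that is to the α-face on which the C10–O bond lies, so the new C8 hydroxyl should come out β and 1,3-anti to the C10 hydroxyl (8R), while the unligated C3 ketone and the conjugated lactone are not reduced by this mild reagent.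

Step 13
Reactants: 27 (4R,6S,7R,8R,10S)-8,10-dihydroxy-3-oxogermacr-11(13)-en-12,6-olide; 28 2-methylpropanoic anhydride
Product: 29 (4R,6S,7S,8R,10S)-10-hydroxy-8-(2-methylpropanoyloxy)-3-oxogermacr-11(13)-en-12,6-olide (CNP0293926.1)
Conditions: 28, DMAP (cat.), Et3N, CH2Cl2, 0 °C
Reagents that add atoms: none
Why: DMAP-catalysed acyl transfer (Steglich-type acylation) should esterify only the secondary C8 hydroxyl, since the tertiary C10 hydroxyl (or the hemiketal hydroxyl) is far less reactive, and no stereocentre is touched.

**Compound list**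

1 | 4-methoxyphenylboronic acid | COc1ccc(cc1)B(O)O | starting material
2 | ethyl (E)-but-2-enoate (ethyl crotonate) | C/C=C/C(=O)OCC | starting material
3 | ethyl (3R)-3-(4-methoxyphenyl)butanoate | CCOC(=O)C[C@@H](C)c1ccc(OC)cc1 | intermediate
4 | (3R)-3-(4-methoxyphenyl)butanoic acid | OC(=O)C[C@@H](C)c1ccc(OC)cc1 | intermediate
5 | (trimethylsilyl)diazomethane | C[Si](C)(C)C=[N+]=[N-] | starting material
6 | (3R)-3-(4-methoxyphenyl)butanoyl chloride | ClC(=O)C[C@@H](C)c1ccc(OC)cc1 | intermediate
7 | (4R)-1-diazo-4-(4-methoxyphenyl)pentan-2-one | [N-]=[N+]=CC(=O)C[C@@H](C)c1ccc(OC)cc1 | intermediate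
8 | (3R)-6-methoxy-3-methyl-3,8a-dihydroazulen-1(2H)-one (Buchner product; C8a not defined) | O=C1C[C@@H](C)C2=CC=C(OC)C=CC12 | intermediate
9 | (4R)-7-methoxy-4-methyl-3,4-dihydronaphthalen-2(1H)-one | O=C1C[C@@H](C)c2ccc(OC)cc2C1 | intermediate
10 | ethyl bromoacetate | CCOC(=O)CBr | starting material
11 | 1-[(4R)-7-methoxy-4-methyl-3,4-dihydronaphthalen-2-yl]pyrrolidine | C[C@@H]1CC(N2CCCC2)=Cc2cc(OC)ccc12 | intermediate
12 | 1-[(4R)-1-(2-ethoxy-2-oxoethyl)-7-methoxy-4-methyl-3,4-dihydronaphthalen-2(1H)-ylidene]pyrrolidinium bromide | CCOC(=O)CC1C(=[N+]2CCCC2)C[C@@H](C)c2ccc(OC)cc12.[Br-] | intermediate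
13 | ethyl 2-[(4R)-7-methoxy-4-methyl-2-oxo-1,2,3,4-tetrahydronaphthalen-1-yl]acetate (both C1 epimers) | CCOC(=O)CC1C(=O)C[C@@H](C)c2ccc(OC)cc12 | intermediate
14 | ethyl 2-[(1R,2S,4R)-2-hydroxy-7-methoxy-4-methyl-1,2,3,4-tetrahydronaphthalen-1-yl]acetate (all-cis) | CCOC(=O)C[C@H]1[C@@H](O)C[C@@H](C)c2ccc(OC)cc12 | intermediate
15 | (3aS,5R,9bR)-8-methoxy-5-methyl-3a,4,5,9b-tetrahydronaphtho[2,1-b]furan-2(1H)-one (cis-fused lactone; C4 methyl, C6–O and C7–C11 all β) | O=C1O[C@H]2C[C@@H](C)c3ccc(OC)cc3[C@H]2C1 | intermediate
16 | lithium 2-[(1R,2S,4R)-2-hydroxy-7-methoxy-4-methyl-1,2,3,4-tetrahydronaphthalen-1-yl]acetate | [Li+].[O-]C(=O)C[C@H]1[C@@H](O)C[C@@H](C)c2ccc(OC)cc12 | intermediate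
17 | lithium 2-[(1R,2S,4R)-2-hydroxy-7-methoxy-4-methyl-1,2,3,4,5,8-hexahydronaphthalen-1-yl]acetate | [Li+].[O-]C(=O)C[C@H]1[C@@H](O)C[C@@H](C)C2=C1CC(OC)=CC2 | intermediate
18 | (3aS,5R,9bR)-5-methyl-3a,4,5,6,7,9b-hexahydronaphtho[2,1-b]furan-2,8(1H,9H)-dione (C10 ketone, C3=C8 alkene) | O=C1O[C@H]2C[C@@H](C)C(CCC(=O)C3)=C3[C@H]2C1 | intermediate
19 | methylmagnesium bromide | C[Mg]Br | starting material
20 | (3aS,5R,8S,9bR)-8-hydroxy-5,8-dimethyl-3a,4,5,6,7,8,9,9b-octahydronaphtho[2,1-b]furan-2(1H)-one (10S: C10 hydroxyl α, C10 methyl β) | O=C1O[C@H]2C[C@@H](C)C(CC[C@](C)(O)C3)=C3[C@H]2C1 | intermediate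
21 | N,N-dimethylmethyleneiminium iodide (Eschenmoser's salt) | C=[N+](C)C.[I-] | starting material
22 | (4R,6S,7R,10S)-octalin lactone with CH2NMe2 at C11 (Mannich base of 20; C11 epimers) | CN(C)CC1C(=O)O[C@H]2C[C@@H](C)C(CC[C@](C)(O)C3)=C3[C@@H]12 | intermediate
23 | trimethylammonium iodide of 22 | C[N+](C)(C)CC1C(=O)O[C@H]2C[C@@H](C)C(CC[C@](C)(O)C3)=C3[C@@H]12.[I-] | intermediate
24 | (3aS,5R,8S,9bS)-8-hydroxy-5,8-dimethyl-1-methylidene-3a,4,5,6,7,8,9,9b-octahydronaphtho[2,1-b]furan-2(1H)-one (germacrane locants 4R,6S,7S,10S; precursor of the key step) | C=C1C(=O)O[C@H]2C[C@@H](C)C(CC[C@](C)(O)C3)=C3[C@@H]12 | intermediate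
25 | secondary ozonide of 24 (1,2,4-trioxolane bridging C3 and C8; configuration at C3 and C8 not defined) | C=C1C(=O)O[C@H]2C[C@@H](C)C34CC[C@](C)(O)CC(OO3)(O4)[C@@H]12 | intermediate
26 | (4R,6S,7S,10S)-10-hydroxy-3,8-dioxogermacr-11(13)-en-12,6-olide (product of the key step; in equilibrium with its 3,10-hemiketal) | C=C1C(=O)O[C@H]2C[C@@H](C)C(=O)CC[C@](C)(O)CC(=O)[C@@H]12 | intermediate
27 | (4R,6S,7R,8R,10S)-8,10-dihydroxy-3-oxogermacr-11(13)-en-12,6-olide (C8 hydroxyl β; the C7 descriptor differs from 26 by CIP priority only) | C=C1C(=O)O[C@H]2C[C@@H](C)C(=O)CC[C@](C)(O)C[C@@H](O)[C@@H]12 | intermediate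
28 | 2-methylpropanoic anhydride (isobutyric anhydride) | CC(C)C(=O)OC(=O)C(C)C | starting material
29 | (4R,6S,7S,8R,10S)-10-hydroxy-8-(2-methylpropanoyloxy)-3-oxogermacr-11(13)-en-12,6-olide (CNP0293926.1) | C=C1C(=O)O[C@H]2C[C@@H](C)C(=O)CC[C@](C)(O)C[C@@H](OC(=O)C(C)C)[C@@H]12 | target

**Totals.** Total step count: 13. Longest linear sequence: 13 steps (from 1 and 2 to 29).

**Steps most likely to fail**

1. Step 11 (key step). What may go wrong: ozone goes on to attack the conjugated methylene once the ring-fusion alkene is used up, or the sensitive dione is lost during work-up through transannular aldol reaction or β-elimination of the lactone oxygen next to the C8 ketone. Fallback: take the second alkene out of the problem by carrying the methylene in masked form. The fallback sets out from Mannich base 22, which is protonated with CF3CO2H to its ammonium trifluoroacetate F1 (an ammonium ion is inert to ozone). F1 is ozonized (O3, CH2Cl2/MeOH, –78 °C; Me2S) to the amino dione F2. F2 is reduced with Me4NBH(OAc)3 as in step 12 to the amino alcohol F3, which is acylated with 28 as in step 13 to the amino ester F4. F4 is quaternized with MeI to the methiodide F5, and NaHCO3 then eliminates trimethylamine. The route is rejoined at 29.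

2. Step 12. What may go wrong: the 3,10-hemiketal ties up the C10 hydroxyl so that boron is not ligated, which would mean no reaction or hydride delivery with poor facial selectivity. Fallback: external instead of internal hydride delivery, followed by correction through inversion. The fallback sets out from 26, which is reduced with NaBH4/CeCl3 in MeOH at –78 °C. If the alcohol formed is the 8S alcohol F6 (the C8 epimer of 27), it is esterified with 2-methylpropanoic acid under Mitsunobu conditions (PPh3, diisopropyl azodicarboxylate), which inverts C8. The route is rejoined at 29.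

3. Step 6. What may go wrong: the catalyst discriminates poorly between the two C1 epimers of 13 (incomplete dynamic kinetic resolution), or the acidic ketone inhibits it. Fallback: set C6 and C7 together by syn addition of hydrogen. The fallback sets out from 13, which is saponified (LiOH) to the keto acid F7 and closed with Ac2O/NaOAc to the enol lactone F8 (C6=C7 double bond). Hydrogenation of F8 over Rh/Al2O3 should add both hydrogens to the face opposite the pseudoaxial C4 methyl. The route is rejoined at 15.

**Further compounds**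

F1 | step 11 | dimethylammonium trifluoroacetate of Mannich base 22 | C[NH+](C)CC1C(=O)O[C@H]2C[C@@H](C)C(CC[C@](C)(O)C3)=C3[C@@H]12.[O-]C(=O)C(F)(F)F
F2 | step 11 | amino dione (26 with CH–CH2NMe2 at C11 in place of C11=C13; C11 epimers) | CN(C)CC1C(=O)O[C@H]2C[C@@H](C)C(=O)CC[C@](C)(O)CC(=O)[C@@H]12
F3 | step 11 | amino alcohol (27 with CH–CH2NMe2 at C11; C11 epimers) | CN(C)CC1C(=O)O[C@H]2C[C@@H](C)C(=O)CC[C@](C)(O)C[C@@H](O)[C@@H]12
F4 | step 11 | amino ester (29 with CH–CH2NMe2 at C11; C11 epimers) | CN(C)CC1C(=O)O[C@H]2C[C@@H](C)C(=O)CC[C@](C)(O)C[C@@H](OC(=O)C(C)C)[C@@H]12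
F5 | step 11 | trimethylammonium iodide of F4 | C[N+](C)(C)CC1C(=O)O[C@H]2C[C@@H](C)C(=O)CC[C@](C)(O)C[C@@H](OC(=O)C(C)C)[C@@H]12.[I-]
F6 | step 12 | 8S alcohol (C8 epimer of 27; C8 hydroxyl α) | C=C1C(=O)O[C@H]2C[C@@H](C)C(=O)CC[C@](C)(O)C[C@H](O)[C@@H]12
F7 | step 6 | 2-[(4R)-7-methoxy-4-methyl-2-oxo-1,2,3,4-tetrahydronaphthalen-1-yl]acetic acid (C1 epimers) | OC(=O)CC1C(=O)C[C@@H](C)c2ccc(OC)cc12
F8 | step 6 | (5R)-8-methoxy-5-methyl-4,5-dihydronaphtho[2,1-b]furan-2(1H)-one (enol lactone, C6=C7) | O=C1CC2=C(O1)C[C@@H](C)c3ccc(OC)cc23
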